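**Retrosynthetic overview**

1. Numbering used: ring A = quinone (C1=O lies between C2–OMe and C6–CH2CH2; C3–H; C4=O; C5–O–ring D); ring B = para-phenylene; ring C = the phenol ring; ring D = meta-phenylene.
2. Ring A is built de novo in one thermal cascade that makes C2–C3 and C4–C5: cyclobutenone 9 supplies C1, C2, C5, C6 with both arms already attached, siloxyalkyne 14 supplies C3 and C4.
3. Enabling feature: the C2(O)–C3(H)–C4(O) edge of ring A is a 1,3-dioxygen pattern around the only unsubstituted ring carbon, flanked by the aryl ether at C5, and C1 (para to C4) needs its oxygen only at the end; this is the pattern a vinylketene and an ynol ether deliver.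
4. 9 comes from a ketene/enol ether [2+2] that joins the ring D piece 6 to the ring B–C piece 4 (Ullmann ether, then double carbonyl methylenation).
5. Ring order: B–O–C ether → cyclobutanone → cyclobutenone → ring A → 18-membered ring by B-alkyl Suzuki closure of the C–D ethano bridge → C1–H oxidised to the quinone → debenzylation.

Key step: step 8

Remarks on the chemistry: siloxyalkyne 14 is assumed not to be purchasable and is made in steps 6 and 7. The target has no stereocentre; 8, 16, F3, F4 and F5 are racemic (8 and F3 as diastereomer mixtures) and their stereocentres are destroyed later, so their SMILES carry no configuration.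

**Route**

Step 1
Reactants: 1 4-(benzyloxy)-3-hydroxybenzaldehyde; 2 methyl 3-(4-iodophenyl)propanoate
Product: 3 methyl 3-{4-[2-(benzyloxy)-5-formylphenoxy]phenyl}propanoate
Conditions: CuI (10 mol%), N,N-dimethylglycine hydrochloride (30 mol%), Cs2CO3, 1,4-dioxane, 90 °C
Reagents that add atoms: none
Why: Ullmann-type copper-catalysed diaryl ether coupling of the phenol with the aryl iodide should form the B–O–C ether, with aldehyde, ester and benzyl ether inert.

Step 2
Reactants: 3 methyl 3-{4-[2-(benzyloxy)-5-formylphenoxy]phenyl}propanoate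
Product: 4 1-(benzyloxy)-4-ethenyl-2-[4-(3-methoxybut-3-en-1-yl)phenoxy]benzene
Conditions: Cp2Ti(CH3)2 (5 equiv), toluene, 70 °C, dark; filtration through basic Al2O3
Reagents that add atoms: bis(cyclopentadienyl)dimethyltitanium, C[Ti](C)(C1C=CC=C1)C1C=CC=C1
Why: Petasis methylenation, in which thermally formed Cp2Ti=CH2 should convert the ester into the 2-methoxy-1-alkene and the aryl aldehyde into the styrene in one pot.

Step 3
Reactants: 5 (3-bromophenoxy)acetic acid
Product: 6 (3-bromophenoxy)acetyl chloride
Conditions: (COCl)2, DMF (cat.), CH2Cl2, 0 °C to rt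
Reagents that add atoms: oxalyl chloride, ClC(=O)C(=O)Cl
Why: standard acid chloride formation through the chloroiminium catalyst; the product is used crude.

Step 4
Reactants: 6 (3-bromophenoxy)acetyl chloride; 4 1-(benzyloxy)-4-ethenyl-2-[4-(3-methoxybut-3-en-1-yl)phenoxy]benzene
Product: 8 3-(2-{4-[2-(benzyloxy)-5-ethenylphenoxy]phenyl}ethyl)-2-(3-bromophenoxy)-3-methoxycyclobutan-1-one (diastereomer mixture), via (3-bromophenoxy)ketene 7 (not isolated)
Conditions: Et3N, CH2Cl2, 40 °C, slow addition of 6
Reagents that add atoms: none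
Why: ketene–enol ether [2+2] cycloaddition, in which the nucleophilic CH2 terminus of the enol ether should bond to the ketene carbonyl carbon and the methoxy-bearing carbon to the aryloxy-bearing carbon; the enol ether is far more nucleophilic than the styrene.

Step 5
Reactants: 8 the cyclobutanone of step 4
Product: 9 3-(2-{4-[2-(benzyloxy)-5-ethenylphenoxy]phenyl}ethyl)-2-(3-bromophenoxy)cyclobut-2-en-1-one
Conditions: DBU, CH2Cl2, 0 °C to rt
Reagents that add atoms: none
Why: E1cB elimination of methanol: the ring hydrogen between C=O and OAr is the more acidic α-hydrogen, so the enolate should form there and expel methoxide from the adjacent quaternary carbon, placing the double bond between the aryloxy-bearing and alkyl-bearing carbons from both diastereomers of 8.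

Step 6
Reactants: 10 ethynyltrimethylsilane
Product: 13 trimethyl({[tri(propan-2-yl)silyl]oxy}ethynyl)silane, via lithium (trimethylsilyl)acetylide 11 (not isolated), via lithium 2-(trimethylsilyl)ethynolate 12 (not isolated)
Conditions: n-BuLi, THF, −78 °C; t-BuOOLi (from t-BuOOH and LiN(SiMe3)2), −78 to 0 °C; i-Pr3SiOTf, −78 °C
Reagents that add atoms: lithium tert-butyl peroxide, [Li+].CC(C)(C)O[O-]; tri(propan-2-yl)silyl trifluoromethanesulfonate, CC(C)[Si](OS(=O)(=O)C(F)(F)F)(C(C)C)C(C)C
Why: oxidation of a lithium acetylide by lithium tert-butyl peroxide to the ynolate, followed by O-silylation, which the bulky silyl triflate should favour over C-silylation.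

Step 7
Reactants: 13 trimethyl({[tri(propan-2-yl)silyl]oxy}ethynyl)silane
Product: 14 (ethynyloxy)tri(propan-2-yl)silane
Conditions: K2CO3 (0.2 equiv), MeOH, 0 °C
Reagents that add atoms: none
Why: base-catalysed methanolysis of the alkynyl C–SiMe3 bond should leave the hindered O–Si(i-Pr)3 bond and the base-stable ynol ether intact.

Step 8
Reactants: 9 the cyclobutenone of step 5; 14 (ethynyloxy)tri(propan-2-yl)silane
Product: 19 3-(2-{4-[2-(benzyloxy)-5-ethenylphenoxy]phenyl}ethyl)-4-(3-bromophenoxy)-5-{[tri(propan-2-yl)silyl]oxy}phenol, via vinylketene 15 (not isolated), via alkenylcyclobutenone 16 (not isolated), via dienylketene 17 (not isolated), via cyclohexadienone 18 (not isolated)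
Conditions: 14 (2 equiv), toluene, 80 °C then 110 °C, sealed tube
Reagents that add atoms: none
Why: Danheiser benzannulation: 4π-electrocyclic opening of 9 gives the (aryloxy)vinylketene 15, whose C=C=O unit adds to 14 in a regiospecific [2+2] (alkyne CH to the ketene carbonyl carbon, siloxy carbon to the aryloxy-bearing α-carbon) to give 16, and these are the two new bonds, C2–C3 and C4–C5 of ring A. 16 then opens (4π) to dienylketene 17, which closes ring A by a thermal disrotatory 6π-electrocyclisation to dienone 18, and 18 tautomerises to phenol 19. The closest known reaction is the annulation of 2,3-disubstituted cyclobutenones with (triisopropylsilyloxy)alkynes to resorcinol monosilyl ethers; here the 2-substituent is an aryloxy group. No stereocentre is formed, since racemic 16 is consumed. The step needs the [2+2] regiochemistry, secured by the polarisation of ketene and ynol ether; inward rotation of the alkenyl group when 16 opens, secured because the donor aryloxy group on the same carbon prefers to rotate outward; and reaction at the alkyne and not at the ring C styrene, secured by the much higher nucleophilicity of the siloxyalkyne.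

Step 9
Reactants: 19 the phenol of step 8
Product: 20 1-(benzyloxy)-2-[4-(2-{2-(3-bromophenoxy)-5-methoxy-3-{[tri(propan-2-yl)silyl]oxy}phenyl}ethyl)phenoxy]-4-ethenylbenzene
Conditions: MeI, K2CO3, acetone, 50 °C
Reagents that add atoms: iodomethane, CI
Why: Williamson methylation of the only free phenol should fix the future C2 methoxy group before any oxidation, since this hydroxyl is para to the aryl ether.

Step 10
Reactants: 20 the methyl ether of step 9
Product: 22 18-membered macrocycle with ring A as the 5-methoxy-3-{[tri(propan-2-yl)silyl]oxy}-1,2-phenylene unit and ring C as benzyl ether, via B-alkyl-9-borabicyclononane 21 (not isolated)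
Conditions: 9-BBN, THF, rt; then PdCl2(dppf) (10 mol%), AsPh3, K3PO4 (aq.), THF/DMF, 60 °C, slow addition (final 2 mM)
Reagents that add atoms: none
Why: anti-Markovnikov hydroboration of the styrene followed by intramolecular B-alkyl Suzuki–Miyaura coupling with the ring D bromide (oxidative addition to zerovalent palladium) should close the saturated C–D bridge directly under high dilution.

Step 11
Reactants: 22 the macrocycle of step 10
Product: 23 macrocyclic phenol (ring A: 3-hydroxy-5-methoxy-1,2-phenylene unit; ring C benzyl ether)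
Conditions: Bu4NF, AcOH, THF, 0 °C
Reagents that add atoms: none
Why: buffered fluoride cleavage of the aryl silyl ether should free the C4 hydroxyl without exposing the electron-rich phenoxide to base and air.

Step 12
Reactants: 23 the macrocyclic phenol of step 11
Product: 24 O-benzyl ether of the target quinone
Conditions: ON(SO3K)2 (2.5 equiv), KH2PO4, acetone/H2O, rt
Reagents that add atoms: potassium nitrosodisulfonate, [K+].[K+].[O-]S(=O)(=O)N([O])S(=O)(=O)[O-]
Why: Teuber oxidation of a phenol with a free para position should deliver oxygen to C1 and give the para-quinone, as for 3-methoxy-5-alkylphenols; the other rings carry no free phenol.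

Step 13
Reactants: 24 the O-benzyl quinone of step 12
Product: 26 target quinone CNP0332646.0, via macrocyclic hydroquinone 25 (not isolated)
Conditions: H2 (1 atm), Pd/C, EtOAc, rt; filter; Ag2O, MgSO4, rt
Reagents that add atoms: none
Why: hydrogenolysis should remove the benzyl ether while the quinone is reversibly reduced to hydroquinone 25, which Ag2O reoxidises without touching the ring C phenol.

**Compound list**

1 | 4-(benzyloxy)-3-hydroxybenzaldehyde | O=Cc1ccc(OCc2ccccc2)c(O)c1 | starting material
2 | methyl 3-(4-iodophenyl)propanoate | COC(=O)CCc1ccc(I)cc1 | starting material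
3 | methyl 3-{4-[2-(benzyloxy)-5-formylphenoxy]phenyl}propanoate | COC(=O)CCc1ccc(Oc2cc(C=O)ccc2OCc2ccccc2)cc1 | intermediate
4 | 1-(benzyloxy)-4-ethenyl-2-[4-(3-methoxybut-3-en-1-yl)phenoxy]benzene | C=C(OC)CCc1ccc(Oc2cc(C=C)ccc2OCc2ccccc2)cc1 | intermediate
5 | (3-bromophenoxy)acetic acid | OC(=O)COc1cccc(Br)c1 | starting material
6 | (3-bromophenoxy)acetyl chloride | O=C(Cl)COc1cccc(Br)c1 | intermediate
7 | (3-bromophenoxy)ketene | O=C=COc1cccc(Br)c1 | intermediate (not isolated)
8 | 3-(2-{4-[2-(benzyloxy)-5-ethenylphenoxy]phenyl}ethyl)-2-(3-bromophenoxy)-3-methoxycyclobutan-1-one, diastereomer mixture | COC1(CCc2ccc(Oc3cc(C=C)ccc3OCc3ccccc3)cc2)CC(=O)C1Oc1cccc(Br)c1 | intermediate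
9 | 3-(2-{4-[2-(benzyloxy)-5-ethenylphenoxy]phenyl}ethyl)-2-(3-bromophenoxy)cyclobut-2-en-1-one | O=C1CC(CCc2ccc(Oc3cc(C=C)ccc3OCc3ccccc3)cc2)=C1Oc1cccc(Br)c1 | intermediate
10 | ethynyltrimethylsilane | C#C[Si](C)(C)C | starting material
11 | lithium (trimethylsilyl)acetylide | [Li]C#C[Si](C)(C)C | intermediate (not isolated)
12 | lithium 2-(trimethylsilyl)ethynolate | [Li]OC#C[Si](C)(C)C | intermediate (not isolated)
13 | trimethyl({[tri(propan-2-yl)silyl]oxy}ethynyl)silane | C[Si](C)(C)C#CO[Si](C(C)C)(C(C)C)C(C)C | intermediate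
14 | (ethynyloxy)tri(propan-2-yl)silane | C#CO[Si](C(C)C)(C(C)C)C(C)C | intermediate
15 | (aryloxy)vinylketene from ring opening of 9 | O=C=C(Oc1cccc(Br)c1)C(=C)CCc1ccc(Oc2cc(C=C)ccc2OCc2ccccc2)cc1 | intermediate (not isolated)
16 | 4-alkenyl-4-(3-bromophenoxy)-3-siloxycyclobut-2-en-1-one, racemic | O=C1C=C(O[Si](C(C)C)(C(C)C)C(C)C)C1(Oc1cccc(Br)c1)C(=C)CCc1ccc(Oc2cc(C=C)ccc2OCc2ccccc2)cc1 | intermediate (not isolated)
17 | dienylketene, ketenyl and alkenyl groups cis | O=C=C/C(O[Si](C(C)C)(C(C)C)C(C)C)=C(Oc1cccc(Br)c1)\C(=C)CCc1ccc(Oc2cc(C=C)ccc2OCc2ccccc2)cc1 | intermediate (not isolated)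
18 | cyclohexa-2,4-dien-1-one tautomer of 19 | O=C1C=C(O[Si](C(C)C)(C(C)C)C(C)C)C(Oc2cccc(Br)c2)=C(CCc2ccc(Oc3cc(C=C)ccc3OCc3ccccc3)cc2)C1 | intermediate (not isolated)
19 | 3-(2-{4-[2-(benzyloxy)-5-ethenylphenoxy]phenyl}ethyl)-4-(3-bromophenoxy)-5-{[tri(propan-2-yl)silyl]oxy}phenol | Oc1cc(O[Si](C(C)C)(C(C)C)C(C)C)c(Oc2cccc(Br)c2)c(CCc2ccc(Oc3cc(C=C)ccc3OCc3ccccc3)cc2)c1 | intermediate
20 | methyl ether of 19 | COc1cc(O[Si](C(C)C)(C(C)C)C(C)C)c(Oc2cccc(Br)c2)c(CCc2ccc(Oc3cc(C=C)ccc3OCc3ccccc3)cc2)c1 | intermediate
21 | B-alkyl-9-borabicyclo[3.3.1]nonane from hydroboration of 20 | COc1cc(O[Si](C(C)C)(C(C)C)C(C)C)c(Oc2cccc(Br)c2)c(CCc2ccc(Oc3cc(CCB4C5CCCC4CCC5)ccc3OCc3ccccc3)cc2)c1 | intermediate (not isolated)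
22 | macrocycle, ring A with OMe and OSi(i-Pr)3, ring C benzyl ether | COc1cc(O[Si](C(C)C)(C(C)C)C(C)C)c2c(c1)CCc1ccc(cc1)Oc1cc(ccc1OCc1ccccc1)CCc1cccc(c1)O2 | intermediate
23 | macrocyclic phenol, ring A with OMe and OH, ring C benzyl ether | COc1cc(O)c2c(c1)CCc1ccc(cc1)Oc1cc(ccc1OCc1ccccc1)CCc1cccc(c1)O2 | intermediate
24 | O-benzyl ether of the target quinone | COC1=CC(=O)C2=C(CCc3ccc(cc3)Oc3cc(ccc3OCc3ccccc3)CCc3cccc(c3)O2)C1=O | intermediate
25 | macrocyclic hydroquinone with free ring C phenol | COc1cc(O)c2c(c1O)CCc1ccc(cc1)Oc1cc(ccc1O)CCc1cccc(c1)O2 | intermediate (not isolated)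
26 | CNP0332646.0 | COC1=CC(=O)C2=C(CCc3ccc(cc3)Oc3cc(ccc3O)CCc3cccc(c3)O2)C1=O | target

**Step count and risks**

Total step count: 13. Longest linear sequence: 10 steps (steps 1, 2, 4, 5, 8, 9, 10, 11, 12, 13).

Steps most likely to fail:

1. Step 5. What may go wrong: methanol is lost toward the ring CH2 instead of toward the aryloxy-bearing carbon, giving the wrong double-bond position, or the base cleaves the strained ring. Fallback (sets out from 6, comes back at 9): 6 is chlorinated at its α-carbon (N-chlorosuccinimide, SOCl2, HCl cat., 70 °C) to 2-(3-bromophenoxy)-2-chloroacetyl chloride F1. Et3N converts F1 into (3-bromophenoxy)chloroketene F2, which should add to enol ether 4 in the same [2+2] sense to give 3-(2-{4-[2-(benzyloxy)-5-ethenylphenoxy]phenyl}ethyl)-2-(3-bromophenoxy)-2-chloro-3-methoxycyclobutan-1-one F3. Zinc dust (THF/AcOH, 0 °C) then inserts into the C–Cl bond next to the carbonyl; the zinc enolate is fixed on the aryloxy-bearing carbon and expels the neighbouring methoxide (Reformatsky-type reductive β-elimination), so the double bond can form only where it is needed, giving 9.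

2. Step 8. What may go wrong: at the temperature needed to open 9, the vinylketene dimerises or acylates the product phenol before the siloxyalkyne traps it, or 14 decomposes. Fallback (sets out from 9, comes back at 19): the vinylketene is made cold from an open-chain precursor and the cascade is run in two stages. LiOH (THF/H2O, 0 °C) adds to the carbonyl of 9 and cleaves the C(=O)–CH2 ring bond; kinetic α-protonation of the dienolate should give 5-{4-[2-(benzyloxy)-5-ethenylphenoxy]phenyl}-2-(3-bromophenoxy)-3-methylidenepentanoic acid F4. Oxalyl chloride gives the acid chloride 5-{4-[2-(benzyloxy)-5-ethenylphenoxy]phenyl}-2-(3-bromophenoxy)-3-methylidenepentanoyl chloride F5. Et3N (CH2Cl2, 0 °C) in the presence of 14 dehydrochlorinates F5 to vinylketene 15, which is trapped at once as 16; 16 is isolated and heated alone (toluene, 90–110 °C) to 19 through 17 and 18. The same two ring A bonds are formed, now at 0 °C.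

3. Step 10. What may go wrong: intermolecular coupling to oligomers, or protodeboronation of the alkylborane, instead of ring closure. Fallback (sets out from 20, comes back at 22): the bridge is closed as a stilbene and then reduced. Vinylation of the aryl bromide of 20 (potassium vinyltrifluoroborate, PdCl2(dppf), Et3N, n-PrOH, 80 °C) gives the bis-styrene 1-(benzyloxy)-4-ethenyl-2-[4-(2-{2-(3-ethenylphenoxy)-5-methoxy-3-{[tri(propan-2-yl)silyl]oxy}phenyl}ethyl)phenoxy]benzene F6. Ring-closing metathesis (second-generation Grubbs catalyst, toluene, 80 °C, 1 mM) should give the macrocyclic stilbene F7 (E/Z mixture, of no consequence). Diimide (TsNHNH2, NaOAc, DME/H2O, reflux) saturates the stilbene without touching the benzyl or silyl ether and gives 22.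

**Further compounds**

F1 | step 5 | 2-(3-bromophenoxy)-2-chloroacetyl chloride | O=C(Cl)C(Cl)Oc1cccc(Br)c1
F2 | step 5 | (3-bromophenoxy)chloroketene | O=C=C(Cl)Oc1cccc(Br)c1
F3 | step 5 | 3-(2-{4-[2-(benzyloxy)-5-ethenylphenoxy]phenyl}ethyl)-2-(3-bromophenoxy)-2-chloro-3-methoxycyclobutan-1-one | COC1(CCc2ccc(Oc3cc(C=C)ccc3OCc3ccccc3)cc2)CC(=O)C1(Cl)Oc1cccc(Br)c1
F4 | step 8 | 5-{4-[2-(benzyloxy)-5-ethenylphenoxy]phenyl}-2-(3-bromophenoxy)-3-methylidenepentanoic acid | OC(=O)C(Oc1cccc(Br)c1)C(=C)CCc1ccc(Oc2cc(C=C)ccc2OCc2ccccc2)cc1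
F5 | step 8 | 5-{4-[2-(benzyloxy)-5-ethenylphenoxy]phenyl}-2-(3-bromophenoxy)-3-methylidenepentanoyl chloride | O=C(Cl)C(Oc1cccc(Br)c1)C(=C)CCc1ccc(Oc2cc(C=C)ccc2OCc2ccccc2)cc1
F6 | step 10 | 1-(benzyloxy)-4-ethenyl-2-[4-(2-{2-(3-ethenylphenoxy)-5-methoxy-3-{[tri(propan-2-yl)silyl]oxy}phenyl}ethyl)phenoxy]benzene | COc1cc(O[Si](C(C)C)(C(C)C)C(C)C)c(Oc2cccc(C=C)c2)c(CCc2ccc(Oc3cc(C=C)ccc3OCc3ccccc3)cc2)c1
F7 | step 10 | macrocyclic stilbene analogue of 22 (E/Z mixture) | COc1cc(O[Si](C(C)C)(C(C)C)C(C)C)c2c(c1)CCc1ccc(cc1)Oc1cc(ccc1OCc1ccccc1)C=Cc1cccc(c1)O2
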